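## The problem

Compound 25 is a 1H-isochromene in which a 2H-pyran (ring A: O2, C1H2, C3=C4) and a cyclohexenone (ring B: C5H2, C6, C7, C8=O) share the tetrasubstituted C4a=C8a bond. O2, C3=C4, C4a=C8a and C8=O form one push–pull dienone that also carries the (E)-propenyl group at C3. Ring B holds two adjacent stereocentres: the quaternary C7 (S), with a methyl and an acyloxy group, and the secondary carbinol C6 (R), whose hydroxyl is trans to the C7 oxygen. C7 has no hydrogen, so it must be made with absolute control; a free C7 hydroxyl can then deliver hydride to a C6 carbonyl on its own face, which gives exactly the trans relationship, so C7 can control C6 but not the reverse. The ester joins a tertiary α-ketol to a benzoic acid with two ortho substituents, and it sits next to a free secondary hydroxyl to which it could migrate. The dienyl enol ether and the propenyl group exclude hydrogenolysis and strong acid. C5 is vinylogously acidic with the C6 oxygen β to it, so strong base invites elimination across C5–C6. The feature the plan uses is that C5 is the γ-carbon of the C8 enone: in a monocyclic 3-acyl-4-methyl-2H-pyran it is an acidic methyl group, while C6 and C7 (with its methyl and oxygen) are the carboxyl and α-carbon of lactic acid.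

## Retrosynthesis

**Ester and protecting groups (25 ⇒ 24 ⇒ 18 + 22).** The C7–O–acyl bond is cut last but one. Carrying the aroyl group through enolate chemistry would expose an ester to strong base and would remove the free C7 hydroxyl needed to direct the C6 reduction. Silyl groups on O6 and on the phenol (24) fall together with buffered fluoride, the only deprotection the dienyl ether and propenyl group tolerate easily. The precursors are alcohol 18 and acid 22, which comes in three steps from aldehyde 19 through 20 and 21 (silylation of the free para hydroxyl, Mitsunobu methylation, Pinnick oxidation). The forward reaction must acylate a tertiary α-ketol with the di-ortho-substituted aroyl chloride 23; this is the hardest conventional step.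

**C6 carbinol (18 ⇒ 17 ⇒ 16).** The C6–H bond is cut back to dione 16. Setting C6 before ring closure would need a second stereocentre in an acyclic precursor and a different ring closure. Here the C7 hydroxyl of 16 directs the hydride, and 16 has a single stereocentre. The forward step must distinguish C6 from C8 (C8 is a doubly vinylogous ester carbonyl and far less electrophilic) and secondary from tertiary hydroxyl in the silylation to 18.

**C5–C6, ring B (16 ⇒ 15).** Cutting C5–C6 turns ring B into a vinylogous Dieckmann closure of 15. Cutting C4a–C5 would need a nucleophile at a tetrasubstituted alkene carbon. Cutting C6–C7 or C7–C8 would form the quaternary centre during ring closure. The C5–C6 cut creates no stereocentre, and the lactate dioxolanone in 15 serves as carrier of chirality, protecting group for O7 and activated acyl donor; its cleavage frees the hydroxyl needed next. The forward step needs γ-deprotonation of one methyl group and C-acylation through a six-membered transition state.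

**C7–C8 (15 ⇒ 14 ⇒ 13 + 10).** The ketone is made by aldol addition of the enolate of dioxolanone 13 to aldehyde 10, then oxidation of carbinol 14. Direct C-acylation with an acid chloride would risk O-acylation and cost extra steps to make the acyl donor. The cut divides 15 into two fragments of similar size, and the acetal centre of 13 fixes C7 during the aldol. The forward reaction asks a hindered enolate to add 1,2 to a deactivated push–pull aldehyde without proton transfer from its 4-methyl group. The 3-acyl-2H-pyrans 10 and 15 should stay closed, since the push–pull conjugation through the ring oxygen is lost on electrocyclic opening, as in ring A of 25 itself.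

**Dioxolanone (13 ⇒ 11 + 12).** Acetalization of (S)-lactic acid 11 with pivalaldehyde 12; both are bulk chemicals, and the S configuration of 11 corresponds to 7S when the electrophile replaces hydrogen with retention.

**Ring A aldehyde (10 ⇒ 9 ⇒ 7).** The pyran C4–CH3 bond is cut to chloride 9 (cross-coupling), and the formyl group and chlorine are both traced to the carbonyl and α-methylene of dihydropyranone 7 (Vilsmeier–Haack–Arnold reaction). The alternative of formylation, O-alkylation, MeLi addition and transposition takes one step more and is kept as a fallback. The forward step needs formylation at pyran C3 and not at C5.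

**Dihydropyranone (7 ⇒ 5 ⇒ 4 ⇒ 2 + 3; 2 ⇒ 1).** The ring O–C bond is opened to hydroxy diketone 6, set free from silyl ether 5. The diketone comes from aldol 4 of ketone 2 with (E)-but-2-enal 3, which supplies the propenyl group with its geometry. Ketone 2 is the silyl ether of commercial 1. Cyclization can only occur onto the distal carbonyl (six-membered ring).

## Roads not taken

**Alternative 1:** The cut is the ester O–C(acyl) bond together with the aryl C1'–C6' bond. A C6-silylated tertiary alcohol such as A1 is heated with diketo-dioxinone A2; loss of acetone unmasks a ketene function that O7 captures, and aldol aromatization of the tethered chain gives resorcylate A3.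
- Merit: a ketene is linear and unhindered, and tertiary alcohols trap acylketenes well. For forming the C7 ester this is better than the acylation in step 16 of the chosen plan.
- Weak points: A3 has both phenols free, while 25 needs the hydrogen-bonded ortho oxygen methylated and the para one free. That is against inherent reactivity and costs a protection, a methylation and a deprotection. The base and acid of the aromatization act on a core that is prone to elimination across C5–C6, and A2 must itself be made.
- Comparison: this road does not address the bicyclic core at all. The chosen plan brings the arene in with its methyl ether already in place through acid 22, and keeps this chemistry as the fallback for step 16.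

**Alternative 2:** The cut is C4a=C8a, with ring A closed afterwards. The open-chain silyl enol ether A4 is folded by an intramolecular Mukaiyama aldol onto the C4a carbonyl and dehydrated to cyclohexenone A5.
- Merit: C6 and C7 are set in the acyclic series under reagent control, and the two oxygens arrive differentiated, so O7 can be freed alone. In this respect it is better than the chosen plan, which needs a directed reduction and a selective silylation to reach the same point.
- Weak points: A4 is a long chain with five oxygenated carbons and four protecting groups. Its enol ether must be regiodefined next to quaternary C7 and has a β-alkoxy group that can eliminate. The electrophile is a vinylogous ester carbonyl of low reactivity, and the dehydration must give a tetrasubstituted alkene. Ring A still has to be closed after oxidative removal of the PMB ether in the presence of an electron-rich dienyl ether.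
- Comparison: the chosen plan builds ring A first and closes ring B by one C–C bond without any stereochemical question, in fewer steps.

**Alternative 3:** The cuts are C7–O and O2–C3. Alkynyl aldehyde A6 is hydroxylated at C7 with dearomatization by the chiral complex formed from [Cu(MeCN)4]PF6, sparteine and O2, and the aldehyde oxygen then adds to the alkyne to give azaphilone A7.
- Merit: the bicyclic skeleton with C7 in place is reached in very few steps from an aromatic aldehyde. This is clearly shorter than the ten steps the chosen plan needs to reach 16.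
- Weak points: A7 is two hydrogens too oxidized at C1/C5. Reaching 16 needs a conjugate reduction that adds hydrogen at C1 and C5 and spares the C6 and C8 carbonyls, the C3=C4 enol ether and the propenyl group, in a chromophore that reacts with nucleophiles at several positions. The oxidation uses a stoichiometric chiral complex at low temperature and depends on the diamine enantiomer required for 7S.
- Comparison: if that reduction were reliable, this would be the shorter route. The chosen plan offers the correct oxidation level at C1 and C5 from the start and takes C7 from lactic acid.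

Key step: step 10

Remark: lithium and potassium enolates or alkoxides that differ from a numbered compound only by a proton and the counter-ion are not numbered separately. Isochromene numbering is used for bicyclic compounds and pyran numbering for monocyclic ring A compounds.

## Route

Step 1
Reactants: 1 4-hydroxybutan-2-one
Product: 2 4-[(tert-butyldimethylsilyl)oxy]butan-2-one
Conditions: TBSCl, imidazole, CH2Cl2, 0 °C → rt
Reagents that add atoms: tert-butyldimethylsilyl chloride, CC(C)(C)[Si](C)(C)Cl
Why: Standard silylation of a primary alcohol; the mild base avoids β-elimination to methyl vinyl ketone and the ether masks the hydroxyl for the enolate chemistry of step 2.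

Step 2
Reactants: 2 4-[(tert-butyldimethylsilyl)oxy]butan-2-one; 3 (E)-but-2-enal
Product: 4 (E)-1-[(tert-butyldimethylsilyl)oxy]-5-hydroxyoct-6-en-3-one (racemic)
Conditions: LiN(iPr)2, THF, −78 °C; then 3, −78 °C; AcOH
Reagents that add atoms: none
Why: Kinetic deprotonation of the methyl ketone at the methyl group and 1,2-aldol addition to the enal; the carbinol centre is removed in step 3 and the E alkene is carried over from 3.

Step 3
Reactants: 4 (E)-1-[(tert-butyldimethylsilyl)oxy]-5-hydroxyoct-6-en-3-one
Product: 5 (E)-1-[(tert-butyldimethylsilyl)oxy]oct-6-ene-3,5-dione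
Conditions: Dess–Martin periodinane, CH2Cl2, 0 °C → rt
Reagents that add atoms: none
Why: Dess–Martin oxidation of a β-hydroxy ketone to the 1,3-diketone, which stops cleanly at the enolizable dione.

Step 4
Reactants: 5 (E)-1-[(tert-butyldimethylsilyl)oxy]oct-6-ene-3,5-dione
Product: 7 6-[(E)-prop-1-enyl]-2,3-dihydro-4H-pyran-4-one, via hydroxy diketone 6 (not isolated)
Conditions: aq. HF, MeCN, 0 °C → rt; then TFA (cat.), CH2Cl2, rt
Reagents that add atoms: none
Why: Desilylation frees the primary alcohol, which adds to the distal carbonyl and loses water (cyclodehydration of a δ-hydroxy β-diketone to a vinylogous ester); attack on the nearer carbonyl would give a four-membered ring.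

Step 5
Reactants: 7 6-[(E)-prop-1-enyl]-2,3-dihydro-4H-pyran-4-one
Product: 9 4-chloro-6-[(E)-prop-1-enyl]-2H-pyran-3-carbaldehyde, via chlorovinyl iminium salt 8 (not isolated)
Conditions: POCl3, DMF, CH2Cl2, 0 → 40 °C; then ice-water
Reagents that add atoms: N,N-dimethylformamide, CN(C)C=O; phosphoryl chloride, O=P(Cl)(Cl)Cl; water, O
Why: Vilsmeier–Haack–Arnold chloroformylation of a ketone with one α-methylene group, the reaction that converts chroman-4-ones, the benzo analogues of 7, into 4-chloro-2H-chromene-3-carbaldehydes; C3 is the only enolizable α-carbon and also the terminus of the dienol ether formed on O-activation, and hydrolysis of 8 gives the push–pull aldehyde.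

Step 6
Reactants: 9 4-chloro-6-[(E)-prop-1-enyl]-2H-pyran-3-carbaldehyde
Product: 10 4-methyl-6-[(E)-prop-1-enyl]-2H-pyran-3-carbaldehyde
Conditions: MeZnCl, Pd(PPh3)4 (cat.), THF, 0 °C → rt
Reagents that add atoms: methylzinc chloride, C[Zn]Cl
Why: Negishi coupling; the β-chloro enal is a vinylogous acid chloride that adds readily to zerovalent palladium, and the organozinc does not add to the aldehyde at this temperature.

Step 7
Reactants: 11 (S)-lactic acid; 12 pivalaldehyde
Product: 13 (2S,5S)-2-tert-butyl-5-methyl-1,3-dioxolan-4-one
Conditions: TsOH·H2O (cat.), H2SO4 (cat.), pentane, reflux, water separator; crystallization from pentane, −78 °C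
Reagents that add atoms: none
Why: Acid-catalysed acetalization under equilibrating conditions; the cis acetal should predominate and is enriched by crystallization, so the new C2 centre (S) is set by the lactate centre and can later relay it.

Step 8
Reactants: 13 (2S,5S)-2-tert-butyl-5-methyl-1,3-dioxolan-4-one; 10 4-methyl-6-[(E)-prop-1-enyl]-2H-pyran-3-carbaldehyde
Product: 14 (2S,5R)-2-tert-butyl-5-{hydroxy[4-methyl-6-((E)-prop-1-enyl)-2H-pyran-3-yl]methyl}-5-methyl-1,3-dioxolan-4-one (both carbinol epimers)
Conditions: LiN(iPr)2, THF, −78 °C; then 10, −78 °C; AcOH (1 equiv), −78 °C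
Reagents that add atoms: none
Why: Aldol addition of a dioxolanone enolate (self-regeneration of stereocentres): the aldehyde approaches the planar enolate on the face opposite the tert-butyl group, so the new carbon takes the place of the lactate hydrogen with retention and the quaternary centre is 5R (later 7S); the carbinol centre is not controlled and is removed in step 9.

Step 9
Reactants: 14 (2S,5R)-2-tert-butyl-5-{hydroxy[4-methyl-6-((E)-prop-1-enyl)-2H-pyran-3-yl]methyl}-5-methyl-1,3-dioxolan-4-one
Product: 15 (2S,5R)-2-tert-butyl-5-methyl-5-{[4-methyl-6-((E)-prop-1-enyl)-2H-pyran-3-yl]carbonyl}-1,3-dioxolan-4-one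
Conditions: Dess–Martin periodinane, pyridine, CH2Cl2, 0 °C → rt
Reagents that add atoms: none
Why: Dess–Martin oxidation of a hindered allylic carbinol under buffered conditions, chosen because the carbinol ionizes easily in acid; the product is a β-keto lactone without α-hydrogen.

Step 10
Reactants: 15 (2S,5R)-2-tert-butyl-5-methyl-5-{[4-methyl-6-((E)-prop-1-enyl)-2H-pyran-3-yl]carbonyl}-1,3-dioxolan-4-one
Product: 16 (7S)-7-hydroxy-7-methyl-3-[(E)-prop-1-enyl]-1H-isochromene-6,8(5H,7H)-dione
Conditions: KN(SiMe3)2 (2.2 equiv), THF, −78 → −20 °C, argon; AcOH, −78 °C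
Reagents that add atoms: none
Why: Proposed new method: KN(SiMe3)2 removes a proton from the pyran 4-methyl group (the future C5), the γ-position of the C8 enone; C7 is quaternary and C8a is sp2, so no α-proton competes, and the trienolate from the more remote propenyl methyl has no unstrained path to the lactone carbonyl and returns by proton exchange. The dienolate terminus adds to the dioxolanone carbonyl, the tetrahedral intermediate expels the acetal oxygen and the resulting hemiacetal alkoxide loses pivalaldehyde, so C5–C6 forms and the C7 hydroxyl is freed in one operation. Ring B closes in a 6-(enolendo)-exo-trig mode; attack through C8a would give a four-membered ring and the enolate oxygen cannot reach the carbonyl, so only C-acylation through C5 is possible. The closest known reaction types are the vinylogous Dieckmann condensation (γ-acylation of a β-methyl enone dienolate by a tethered ester) and the Claisen acylation of enolates by 1,3-dioxolan-4-ones; their combination in one substrate has not been shown. No stereocentre is created, and C7, fixed in step 8, has no hydrogen and cannot epimerize. The step needs the base to act only as a base, which its bulk secures, and a driving force, which the second equivalent supplies by converting the product into its vinylogous 1,3-diketonate; cold acidification under argon then returns the dione without air oxidation.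

Step 11
Reactants: 16 (7S)-7-hydroxy-7-methyl-3-[(E)-prop-1-enyl]-1H-isochromene-6,8(5H,7H)-dione
Product: 17 (6R,7S)-6,7-dihydroxy-7-methyl-3-[(E)-prop-1-enyl]-6,7-dihydro-1H-isochromen-8(5H)-one
Conditions: Me4NBH(OAc)3, MeCN/AcOH, −30 → 0 °C
Reagents that add atoms: none
Why: Hydroxyl-directed triacetoxyborohydride reduction (Evans–Saksena type): the C7 hydroxyl binds boron and delivers hydride to the adjacent C6 carbonyl on the face that bears O7, so the new hydroxyl ends trans to O7 (6R); the reagent does not reduce ketones without such delivery, and C8, a doubly vinylogous ester carbonyl, is far less electrophilic than the isolated C6 ketone.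

Step 12
Reactants: 17 (6R,7S)-6,7-dihydroxy-7-methyl-3-[(E)-prop-1-enyl]-6,7-dihydro-1H-isochromen-8(5H)-one
Product: 18 (6R,7S)-7-hydroxy-7-methyl-3-[(E)-prop-1-enyl]-6-[(triethylsilyl)oxy]-6,7-dihydro-1H-isochromen-8(5H)-one
Conditions: Et3SiCl, imidazole, CH2Cl2, −20 → 0 °C
Reagents that add atoms: chlorotriethylsilane, CC[Si](Cl)(CC)CC
Why: Silyl chlorides react with the secondary hydroxyl far faster than with the tertiary α-ketol; the small triethylsilyl group leaves room for the acylation of step 16.

Step 13
Reactants: 19 2,4-dihydroxy-6-methylbenzaldehyde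
Product: 20 2-hydroxy-6-methyl-4-[(triisopropylsilyl)oxy]benzaldehyde
Conditions: iPr3SiCl, imidazole, CH2Cl2, 0 °C → rt
Reagents that add atoms: chlorotriisopropylsilane, CC(C)[Si](Cl)(C(C)C)C(C)C
Why: The ortho hydroxyl is hydrogen-bonded to the formyl group and hindered, so silylation occurs at the para hydroxyl.

Step 14
Reactants: 20 2-hydroxy-6-methyl-4-[(triisopropylsilyl)oxy]benzaldehyde
Product: 21 2-methoxy-6-methyl-4-[(triisopropylsilyl)oxy]benzaldehyde
Conditions: MeOH, PPh3, DIAD, THF, 0 °C → rt
Reagents that add atoms: methanol, CO
Why: Mitsunobu etherification of a phenol under neutral conditions, which spares the aryl silyl ether that carbonate bases could cleave.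

Step 15
Reactants: 21 2-methoxy-6-methyl-4-[(triisopropylsilyl)oxy]benzaldehyde
Product: 22 2-methoxy-6-methyl-4-[(triisopropylsilyl)oxy]benzoic acid
Conditions: NaClO2, NaH2PO4, 2-methylbut-2-ene, t-BuOH/H2O, rt
Reagents that add atoms: sodium chlorite, [Na+].[O-]Cl=O
Why: Pinnick oxidation; the alkene scavenger protects the electron-rich ring from chlorination and the buffered medium leaves the silyl ether intact.

Step 16
Reactants: 22 2-methoxy-6-methyl-4-[(triisopropylsilyl)oxy]benzoic acid; 18 (6R,7S)-7-hydroxy-7-methyl-3-[(E)-prop-1-enyl]-6-[(triethylsilyl)oxy]-6,7-dihydro-1H-isochromen-8(5H)-one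
Product: 24 (6R,7S)-7-methyl-8-oxo-3-[(E)-prop-1-enyl]-6-[(triethylsilyl)oxy]-5,6,7,8-tetrahydro-1H-isochromen-7-yl 2-methoxy-6-methyl-4-[(triisopropylsilyl)oxy]benzoate, via aroyl chloride 23 (not isolated)
Conditions: 22, (COCl)2, DMF (cat.), CH2Cl2, 0 °C → rt, evaporate; then 18, DMAP, Et3N, ClCH2CH2Cl, 60 °C
Reagents that add atoms: none
Why: Acid chloride formation followed by DMAP-catalysed acylation of a tertiary α-ketol, a known way to esterify C7 hydroxyls of this ring type; the electron-rich aroyl chloride ionizes readily to an acylpyridinium ion, and the neutral amine conditions avoid an alkoxide that could shift the silyl group or eliminate across C5–C6.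

Step 17
Reactants: 24 (6R,7S)-7-methyl-8-oxo-3-[(E)-prop-1-enyl]-6-[(triethylsilyl)oxy]-5,6,7,8-tetrahydro-1H-isochromen-7-yl 2-methoxy-6-methyl-4-[(triisopropylsilyl)oxy]benzoate
Product: 25 (6R,7S)-6-hydroxy-7-methyl-8-oxo-3-[(E)-prop-1-enyl]-5,6,7,8-tetrahydro-1H-isochromen-7-yl 4-hydroxy-2-methoxy-6-methylbenzoate
Conditions: Bu4NF, AcOH, THF, 0 °C → rt
Reagents that add atoms: none
Why: Fluoride cleaves the aryl and the alkyl silyl ether in one operation; acetic acid buffers the medium so that neither acyl migration from O7 to O6 nor elimination across C5–C6 is triggered.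

## Compound list

1 | 4-hydroxybutan-2-one | CC(=O)CCO | starting material
2 | 4-[(tert-butyldimethylsilyl)oxy]butan-2-one | CC(=O)CCO[Si](C)(C)C(C)(C)C | intermediate
3 | (E)-but-2-enal | C/C=C/C=O | starting material
4 | (E)-1-[(tert-butyldimethylsilyl)oxy]-5-hydroxyoct-6-en-3-one (racemic) | C/C=C/C(O)CC(=O)CCO[Si](C)(C)C(C)(C)C | intermediate
5 | (E)-1-[(tert-butyldimethylsilyl)oxy]oct-6-ene-3,5-dione | C/C=C/C(=O)CC(=O)CCO[Si](C)(C)C(C)(C)C | intermediate
6 | (E)-1-hydroxyoct-6-ene-3,5-dione | C/C=C/C(=O)CC(=O)CCO | intermediate (not isolated)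
7 | 6-[(E)-prop-1-enyl]-2,3-dihydro-4H-pyran-4-one | C/C=C/C1=CC(=O)CCO1 | intermediate
8 | N-{[4-chloro-6-((E)-prop-1-enyl)-2H-pyran-3-yl]methylidene}-N-methylmethanaminium dichlorophosphate | C/C=C/C1=CC(Cl)=C(C=[N+](C)C)CO1.[O-]P(=O)(Cl)Cl | intermediate (not isolated)
9 | 4-chloro-6-[(E)-prop-1-enyl]-2H-pyran-3-carbaldehyde | C/C=C/C1=CC(Cl)=C(C=O)CO1 | intermediate
10 | 4-methyl-6-[(E)-prop-1-enyl]-2H-pyran-3-carbaldehyde | C/C=C/C1=CC(C)=C(C=O)CO1 | intermediate
11 | (S)-lactic acid | C[C@H](O)C(=O)O | starting material
12 | pivalaldehyde (2,2-dimethylpropanal) | CC(C)(C)C=O | starting material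
13 | (2S,5S)-2-tert-butyl-5-methyl-1,3-dioxolan-4-one (cis) | C[C@@H]1O[C@H](C(C)(C)C)OC1=O | intermediate
14 | (2S,5R)-2-tert-butyl-5-{hydroxy[4-methyl-6-((E)-prop-1-enyl)-2H-pyran-3-yl]methyl}-5-methyl-1,3-dioxolan-4-one (carbinol epimers) | C/C=C/C1=CC(C)=C(CO1)C(O)[C@@]1(C)O[C@H](C(C)(C)C)OC1=O | intermediate
15 | (2S,5R)-2-tert-butyl-5-methyl-5-{[4-methyl-6-((E)-prop-1-enyl)-2H-pyran-3-yl]carbonyl}-1,3-dioxolan-4-one | C/C=C/C1=CC(C)=C(CO1)C(=O)[C@@]1(C)O[C@H](C(C)(C)C)OC1=O | intermediate
16 | (7S)-7-hydroxy-7-methyl-3-[(E)-prop-1-enyl]-1H-isochromene-6,8(5H,7H)-dione | C/C=C/C1=CC2=C(CO1)C(=O)[C@@](C)(O)C(=O)C2 | intermediate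
17 | (6R,7S)-6,7-dihydroxy-7-methyl-3-[(E)-prop-1-enyl]-6,7-dihydro-1H-isochromen-8(5H)-one | C/C=C/C1=CC2=C(CO1)C(=O)[C@@](C)(O)[C@H](O)C2 | intermediate
18 | (6R,7S)-7-hydroxy-7-methyl-3-[(E)-prop-1-enyl]-6-[(triethylsilyl)oxy]-6,7-dihydro-1H-isochromen-8(5H)-one | C/C=C/C1=CC2=C(CO1)C(=O)[C@@](C)(O)[C@H](O[Si](CC)(CC)CC)C2 | intermediate
19 | 2,4-dihydroxy-6-methylbenzaldehyde | Cc1cc(O)cc(O)c1C=O | starting material
20 | 2-hydroxy-6-methyl-4-[(triisopropylsilyl)oxy]benzaldehyde | Cc1cc(O[Si](C(C)C)(C(C)C)C(C)C)cc(O)c1C=O | intermediate
21 | 2-methoxy-6-methyl-4-[(triisopropylsilyl)oxy]benzaldehyde | Cc1cc(O[Si](C(C)C)(C(C)C)C(C)C)cc(OC)c1C=O | intermediate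
22 | 2-methoxy-6-methyl-4-[(triisopropylsilyl)oxy]benzoic acid | Cc1cc(O[Si](C(C)C)(C(C)C)C(C)C)cc(OC)c1C(=O)O | intermediate
23 | 2-methoxy-6-methyl-4-[(triisopropylsilyl)oxy]benzoyl chloride | Cc1cc(O[Si](C(C)C)(C(C)C)C(C)C)cc(OC)c1C(=O)Cl | intermediate (not isolated)
24 | (6R,7S)-7-methyl-8-oxo-3-[(E)-prop-1-enyl]-6-[(triethylsilyl)oxy]-5,6,7,8-tetrahydro-1H-isochromen-7-yl 2-methoxy-6-methyl-4-[(triisopropylsilyl)oxy]benzoate | C/C=C/C1=CC2=C(CO1)C(=O)[C@@](C)(OC(=O)c1c(C)cc(O[Si](C(C)C)(C(C)C)C(C)C)cc1OC)[C@H](O[Si](CC)(CC)CC)C2 | intermediate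
25 | (6R,7S)-6-hydroxy-7-methyl-8-oxo-3-[(E)-prop-1-enyl]-5,6,7,8-tetrahydro-1H-isochromen-7-yl 4-hydroxy-2-methoxy-6-methylbenzoate | C/C=C/C1=CC2=C(CO1)C(=O)[C@@](C)(OC(=O)c1c(C)cc(O)cc1OC)[C@H](O)C2 | target

## Step count and least certain steps

Total: 17 steps. Longest linear sequence: 13 steps (steps 1–6, 8–12, 16, 17); step 7 and steps 13–15 are side branches.

**Step 10 (key step, proposed new method).** Most likely to go wrong: fragmentation of the non-enolizable β-keto lactone by retro-Claisen attack at C8 of any alkoxide formed, condensation of the released pivalaldehyde with the dienolate or the product enolate, or air oxidation of the product enolate to the fully unsaturated isochromenedione. Fallback with known chemistry, starting from 14: methanolysis of the dioxolanone (K2CO3, MeOH, 0 °C, loss of pivalaldehyde) gives methyl ester diol F1. MnO2 in CH2Cl2 oxidizes only the allylic secondary alcohol to keto ester F2. Silylation of the tertiary hydroxyl (Et3SiOTf, 2,6-lutidine) gives silyl ether F3. A vinylogous Dieckmann condensation onto the methyl ester (KN(SiMe3)2, THF, −78 → 0 °C), a known reaction type, gives bicyclic silyl ether F4. HF·pyridine then frees the C7 hydroxyl and the route is rejoined at 16.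

**Step 5.** Most likely to go wrong: electrophilic attack at pyran C5 (the α-carbon of the vinylogous ester) or on the propenyl chain instead of C3, and acid-induced oligomerization of the trienyl ether. Fallback starting from 7, introducing the formyl carbon under basic conditions: Claisen formylation of the kinetic C3 enolate (LiN(iPr)2, then ethyl formate) gives hydroxymethylidene ketone F5. O-alkylation (2-iodopropane, K2CO3, acetone) gives isopropoxymethylidene ketone F6. Addition of MeLi (CeCl3, THF, −78 °C) to the ketone gives tertiary carbinol F7, which in dilute aqueous HCl ionizes and is hydrolysed with allylic transposition to aldehyde 10. The route is rejoined at 10 and chloride 9 is bypassed.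

**Step 8.** Most likely to go wrong: proton transfer from the vinylogously acidic 4-methyl group of 10 to the enolate instead of addition, and retro-aldol reversal of a crowded aldolate formed from a deactivated aldehyde. Fallback starting from 9 and 13, with the aldol moved one stage earlier: the enolate of 13 adds to chloro aldehyde 9, which has no acidic methyl group and a more electrophilic carbonyl, to give chloro carbinol F8. Dess–Martin oxidation gives chloro ketone F9, and the Negishi methylation (MeZnCl, Pd(PPh3)4, THF) is then carried out on F9. The route is rejoined at 15.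

**Step 11.** Most likely to go wrong: loss of site or face control, through delivery to C8, through slow reaction if the C6 carbonyl is partly masked by enolization toward C5, or through undirected reduction on the other face. Fallback starting from 16, replacing internal delivery by catalyst control: the C7 hydroxyl is capped (Me3SiCl, imidazole) to give trimethylsilyl ether F10. The C6 ketone is reduced with BH3·SMe2 and (S)-2-methyl-CBS-oxazaborolidine (Corey–Bakshi–Shibata reduction, quaternary C7 taken as the large group) to give alcohol F11. Methanolysis of the silyl ether (citric acid, MeOH) rejoins the route at 17.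

**Step 16.** Most likely to go wrong: acylation too slow at the crowded tertiary hydroxyl, so that silyl migration from O6 to O7, elimination across C5–C6 or decomposition of the aroyl chloride take over. Fallback starting from 18, building the arene on O7: heating 18 with dioxinone A2 in toluene (loss of acetone, capture of the ketene by O7) gives triketo ester F12. Base-induced aldol aromatization gives resorcylate F13. Silylation of the free para hydroxyl (iPr3SiCl, imidazole) gives silyl ether F14, and Mitsunobu methylation of the hydrogen-bonded ortho hydroxyl (MeOH, PPh3, DIAD) rejoins the route at 24.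

## Further compounds

F1 | step 10 | methyl (2R)-2,3-dihydroxy-2-methyl-3-[4-methyl-6-((E)-prop-1-enyl)-2H-pyran-3-yl]propanoate (carbinol epimers) | C/C=C/C1=CC(C)=C(CO1)C(O)[C@@](C)(O)C(=O)OC
F2 | step 10 | methyl (2R)-2-hydroxy-2-methyl-3-[4-methyl-6-((E)-prop-1-enyl)-2H-pyran-3-yl]-3-oxopropanoate | C/C=C/C1=CC(C)=C(CO1)C(=O)[C@@](C)(O)C(=O)OC
F3 | step 10 | methyl (2R)-2-methyl-3-[4-methyl-6-((E)-prop-1-enyl)-2H-pyran-3-yl]-3-oxo-2-[(triethylsilyl)oxy]propanoate | C/C=C/C1=CC(C)=C(CO1)C(=O)[C@@](C)(O[Si](CC)(CC)CC)C(=O)OC
F4 | step 10 | (7S)-7-methyl-3-[(E)-prop-1-enyl]-7-[(triethylsilyl)oxy]-1H-isochromene-6,8(5H,7H)-dione | C/C=C/C1=CC2=C(CO1)C(=O)[C@@](C)(O[Si](CC)(CC)CC)C(=O)C2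
F5 | step 5 | 3-(hydroxymethylidene)-6-[(E)-prop-1-enyl]-2,3-dihydro-4H-pyran-4-one | C/C=C/C1=CC(=O)C(=CO)CO1
F6 | step 5 | 3-[(propan-2-yloxy)methylidene]-6-[(E)-prop-1-enyl]-2,3-dihydro-4H-pyran-4-one | C/C=C/C1=CC(=O)C(=COC(C)C)CO1
F7 | step 5 | 4-methyl-3-[(propan-2-yloxy)methylidene]-6-[(E)-prop-1-enyl]-3,4-dihydro-2H-pyran-4-ol (racemic) | C/C=C/C1=CC(C)(O)C(=COC(C)C)CO1
F8 | step 8 | (2S,5R)-2-tert-butyl-5-{[4-chloro-6-((E)-prop-1-enyl)-2H-pyran-3-yl](hydroxy)methyl}-5-methyl-1,3-dioxolan-4-one (carbinol epimers) | C/C=C/C1=CC(Cl)=C(CO1)C(O)[C@@]1(C)O[C@H](C(C)(C)C)OC1=O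
F9 | step 8 | (2S,5R)-2-tert-butyl-5-{[4-chloro-6-((E)-prop-1-enyl)-2H-pyran-3-yl]carbonyl}-5-methyl-1,3-dioxolan-4-one | C/C=C/C1=CC(Cl)=C(CO1)C(=O)[C@@]1(C)O[C@H](C(C)(C)C)OC1=O
F10 | step 11 | (7S)-7-methyl-3-[(E)-prop-1-enyl]-7-[(trimethylsilyl)oxy]-1H-isochromene-6,8(5H,7H)-dione | C/C=C/C1=CC2=C(CO1)C(=O)[C@@](C)(O[Si](C)(C)C)C(=O)C2
F11 | step 11 | (6R,7S)-6-hydroxy-7-methyl-3-[(E)-prop-1-enyl]-7-[(trimethylsilyl)oxy]-6,7-dihydro-1H-isochromen-8(5H)-one | C/C=C/C1=CC2=C(CO1)C(=O)[C@@](C)(O[Si](C)(C)C)[C@H](O)C2
F12 | step 16 | (6R,7S)-7-methyl-8-oxo-3-[(E)-prop-1-enyl]-6-[(triethylsilyl)oxy]-5,6,7,8-tetrahydro-1H-isochromen-7-yl 3,5,7-trioxooctanoate | C/C=C/C1=CC2=C(CO1)C(=O)[C@@](C)(OC(=O)CC(=O)CC(=O)CC(C)=O)[C@H](O[Si](CC)(CC)CC)C2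
F13 | step 16 | (6R,7S)-7-methyl-8-oxo-3-[(E)-prop-1-enyl]-6-[(triethylsilyl)oxy]-5,6,7,8-tetrahydro-1H-isochromen-7-yl 2,4-dihydroxy-6-methylbenzoate | C/C=C/C1=CC2=C(CO1)C(=O)[C@@](C)(OC(=O)c1c(C)cc(O)cc1O)[C@H](O[Si](CC)(CC)CC)C2
F14 | step 16 | (6R,7S)-7-methyl-8-oxo-3-[(E)-prop-1-enyl]-6-[(triethylsilyl)oxy]-5,6,7,8-tetrahydro-1H-isochromen-7-yl 2-hydroxy-6-methyl-4-[(triisopropylsilyl)oxy]benzoate | C/C=C/C1=CC2=C(CO1)C(=O)[C@@](C)(OC(=O)c1c(C)cc(O[Si](C(C)C)(C(C)C)C(C)C)cc1O)[C@H](O[Si](CC)(CC)CC)C2
A1 | alternative 1 | (6R,7S)-6-[(tert-butyldimethylsilyl)oxy]-7-hydroxy-7-methyl-3-[(E)-prop-1-enyl]-6,7-dihydro-1H-isochromen-8(5H)-one | C/C=C/C1=CC2=C(CO1)C(=O)[C@@](C)(O)[C@H](O[Si](C)(C)C(C)(C)C)C2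
A2 | alternative 1 | 2,2-dimethyl-6-(2,4-dioxopentyl)-4H-1,3-dioxin-4-one | CC(=O)CC(=O)CC1=CC(=O)OC(C)(C)O1
A3 | alternative 1 | (6R,7S)-6-[(tert-butyldimethylsilyl)oxy]-7-methyl-8-oxo-3-[(E)-prop-1-enyl]-5,6,7,8-tetrahydro-1H-isochromen-7-yl 2,4-dihydroxy-6-methylbenzoate | C/C=C/C1=CC2=C(CO1)C(=O)[C@@](C)(OC(=O)c1c(C)cc(O)cc1O)[C@H](O[Si](C)(C)C(C)(C)C)C2
A4 | alternative 2 | (4S,5R,8E,10E)-5-[(tert-butyldimethylsilyl)oxy]-9-methoxy-1-[(4-methoxybenzyl)oxy]-4-methyl-4-[(triethylsilyl)oxy]-3-[(trimethylsilyl)oxy]dodeca-2,8,10-trien-7-one | C/C=C/C(OC)=C\C(=O)C[C@@H](O[Si](C)(C)C(C)(C)C)[C@](C)(O[Si](CC)(CC)CC)C(O[Si](C)(C)C)=CCOCc1ccc(OC)cc1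
A5 | alternative 2 | (5R,6S)-5-[(tert-butyldimethylsilyl)oxy]-2-{[(4-methoxybenzyl)oxy]methyl}-3-[(1E,3E)-2-methoxypenta-1,3-dien-1-yl]-6-methyl-6-[(triethylsilyl)oxy]cyclohex-2-en-1-one | C/C=C/C(OC)=C\C1=C(COCc2ccc(OC)cc2)C(=O)[C@@](C)(O[Si](CC)(CC)CC)[C@H](O[Si](C)(C)C(C)(C)C)C1
A6 | alternative 3 | 2,4-dihydroxy-3-methyl-6-[(E)-pent-3-en-1-ynyl]benzaldehyde | C/C=C/C#Cc1cc(O)c(C)c(O)c1C=O
A7 | alternative 3 | (7S)-7-hydroxy-7-methyl-3-[(E)-prop-1-enyl]-6H-isochromene-6,8(7H)-dione | C/C=C/C1=CC2=CC(=O)[C@](C)(O)C(=O)C2=CO1
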